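All runs come from a simulation from invented constants, and the scatter is random.

Start from a ratio: the flask holds 20.0 free monomer for each initiator. A bench rule turns this into a chain length: assume each initiator begins one chain, and multiply the ratio by the part reacted.

all flasks: free monomer 0.20 mM
- dusk: initiator 5 µM; run made earlier
- spring: initiator 20 µM; run made earlier
- flask: initiator 10 µM; time 20 min

| run | time / min | monomer in chains / % | free monomer / % |
|---|---|---|---|
| dusk | 2.00 | 6 | 94 |
| dusk | 6.00 | 18 | 78 |
| dusk | 12.0 | 36 | 62 |
| dusk | 15.0 | 44 | 54 |
| dusk | 25.0 | 61 | 37 |
| spring | 2.00 | 12 | 84 |
| spring | 6.00 | 39 | 59 |
| spring | 12.0 | 61 | 34 |
| spring | 15.0 | 73 | 25 |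
| spring | 25.0 | 88 | 8 |

(readings scatter by 1.5 percentage points)

1. average number of monomer units in a chain (chains begun, living or dead) at 20 min
2. part of the free monomer that has reacted at 20 min

- the average divides the monomer in chains by the number of chains begun, living and dead together
- the earlier runs do not show the number of chains; that part of a forecast is a guess

To get the part reacted, replace each curve by its mean. Take the pseudo-first-order constant as ln(charge over free monomer left) divided by time. The last readings give 0.0398 /min for dusk and 0.101 /min for spring. The flask has twice the initiator of dusk, and spring has twice that of the flask, so take the geometric mean of the two constants as an estimate, read from scattered readings, of the mean decay constant of the flask, 0.0634 /min.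

Over 20 min this gives 71.9% reacted. Repeat it with the readings at 15.0 min and it gives 70.8%, so the choice of reading moves the estimate by 1 percentage point, while a single reading scatters by 1.5 points.

The bench rule then gives 14.4 units per chain. Now find its border. If the constant follows the number of growing chains and each initiator made one, spring over dusk would read 4.00. The last readings give 2.54, which is less, so, read this way, one chain for each initiator does not fit these two runs. Treat 14.4 as an estimate on the low side: for the same monomer in chains, fewer chains mean longer ones. The readings do not show how many chains there are.

The forecast gives 70% reacted, against my 71.9%, and 30 units per chain, “with wide limits”.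

The flask gives 84.9 units per chain and 71.9% reacted, by this scheme:

    free monomer + initiator → living end + monomer in chains (k = 27.4 /M/s)
    free monomer + living end → monomer in chains + living end, rate k2*[living end]*[free monomer] (k = 651 /M/s)
    free monomer + initiator → spent initiator A (k = 64.2 /M/s)
    2 initiator → spent initiator B (k = 1780 /M/s)

At 20.0 min the living end in the flask stands at 0.00165 mM, against 10 µM of initiator charged. Now carry 0.0634 /min to the same flask stopped at 8.0 min: it gives 39.8% reacted, and in that flask 39.2% of the free monomer has reacted.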